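**Retrosynthetic overview**
1. Target ⇒ bis-ynoate by a final syn semi-hydrogenation that sets both Z alkenes; the C3–O ester bond ⇒ decalin alcohol (8,9-diol as acetonide) + (S)-4-(hex-2-ynoyloxy)hex-2-ynoic acid.
2. Ring B of the core: isopropenyl ⇐ acetyl (Wittig); 8α,9α-diol ⇐ OsO4 on a C8=C9 alkene; C7 ⇐ cuprate addition to a C7=C8–C9=O enone; C10–H ⇐ dissolving-metal reduction. All four centres are steered by the axial C5 methyl.
3. Key disconnection: ring A (C1, C2, C3, C4, C5, C10) ⇒ retro inverse-electron-demand [4+2] across C2–C3 and C4–C5, giving achiral 2-ethenyl-3-methylcyclohex-2-en-1-one (ring B) + (E)-prop-1-enyl triethylsilyl ether, joined under a chiral silylium/IDPi catalyst.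
4. Enabling feature: the C9 oxygen of ring B sits next to C10, and C10 carries C1. At the ketone level, C9=O makes C5=C10–C1=C2 an electron-poor cross-conjugated diene with electrophilic C5 (the carbon of the angular methyl), matched to the enol ether C3=C4 that brings the C3 oxygen and the C4 methyl.
5. Ring order: ring B is bought as a cyclohexenone; ring A is formed in the key step, which also sets C3, C4 and the quaternary C5.

Key step: step 5

Remark: decalin positions follow eremophilane numbering (ring A = C1, C2, C3, C4, C5, C10; ring B = C5 to C10; methyls on C4 and C5; C11 on C7), β is the face of the C5 methyl, and the enantiopure propargylic alcohol used for the side chain is taken as purchasable.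

**Step 1**
Reactants: 1 3-methylcyclohex-2-en-1-one
Product: 2 2-iodo-3-methylcyclohex-2-en-1-one
Conditions: I2, pyridine, CH2Cl2, 0 °C to rt
Reagents that add atoms: iodine, II
Why: α-Iodination of the enone (conjugate addition of pyridine, iodination of the enolate, E1cB loss of pyridinium) puts the halogen on the future C10; no stereocenter is formed.

**Step 2**
Reactants: 2 2-iodo-3-methylcyclohex-2-en-1-one
Product: 3 2-ethenyl-3-methylcyclohex-2-en-1-one
Conditions: Bu3SnCH=CH2, PdCl2(PhCN)2 (5 mol%), AsPh3, CuI, NMP, rt to 50 °C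
Reagents that add atoms: tributyl(vinyl)stannane, C=C[Sn](CCCC)(CCCC)CCCC
Why: Stille cross-coupling of the α-iodoenone (oxidative addition, tin-to-palladium transmetalation, reductive elimination) attaches the C1=C2 vinyl group; no stereocenter is formed.

**Step 3**
Reactants: 4 prop-2-en-1-ol
Product: 5 triethyl(prop-2-en-1-yloxy)silane
Conditions: Et3SiCl, imidazole, CH2Cl2, 0 °C
Reagents that add atoms: chlorotriethylsilane, CC[Si](Cl)(CC)CC
Why: Imidazole-promoted O-silylation of a primary alcohol is routine and gives the allyl silyl ether needed for the isomerisation.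

**Step 4**
Reactants: 5 triethyl(prop-2-en-1-yloxy)silane
Product: 6 triethyl[(E)-prop-1-en-1-yloxy]silane
Conditions: [Ir(cod)(PMePh2)2]PF6 (1 mol%, activated with H2), THF, rt
Reagents that add atoms: none
Why: Iridium-hydride-catalysed allyl ether to enol ether isomerisation (1,3-hydrogen shift through a π-allyl hydride) is known to give (E)-prop-1-enyl silyl ethers selectively.

**Step 5**
Reactants: 3 2-ethenyl-3-methylcyclohex-2-en-1-one; 6 triethyl[(E)-prop-1-en-1-yloxy]silane
Product: 7 4β,5β-dimethyl-3α-(triethylsilyloxy)decal-1(10)-en-9-one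
Conditions: chiral IDPi Brønsted acid (binaphthyl-derived imidodiphosphorimidate with N-SO2CF3 groups, 3 mol%), 3 (1.3 equiv), toluene, −60 to −30 °C; Et3N quench
Reagents that add atoms: none
Why: Proposed new method: protodesilylation of a little 6 turns the IDPi acid into a chiral silylium ion pair that binds the C9 carbonyl of 3, so that the cross-conjugated 2-vinyl enone becomes an electron-poor diene whose β-carbon C5 is attacked by the nucleophilic C4 of 6 while C3 closes onto the vinyl terminus C2 in a highly asynchronous inverse-electron-demand [4+2] cycloaddition, the Et3Si group staying on the C3 oxygen and the silylium catalyst leaving the C9 oxygen. The closest known reaction types are the thermal and Lewis-acid-promoted inverse-demand Diels–Alder reactions of 2-acyl-1,3-dienes and vinylquinones with enol ethers, and the enantioselective silylium/IDPi-catalysed Mukaiyama–Michael and Diels–Alder reactions of unsaturated carbonyl compounds. Ring A is closed by intermolecular [4+2] cycloaddition, suprafacial on both components (at the stepwise limit a Mukaiyama–Michael addition followed by a 6-(enolendo)-exo-trig vinylogous aldol closure). The E geometry of 6 fixes C3–O trans to the C4 methyl, the endo position of the silyloxy group places the C4 methyl cis to the C5 methyl, and the confined chiral anion selects the diene face that becomes α at C5, which gives C3, C4 and C5 their absolute configuration (the catalyst antipode that does this is fixed in a pilot run). The step needs regio-, endo- and enantioface selectivity: the polarity match (nucleophilic C4, electrophilic C5) secures the regiochemistry, O-closure to a dihydropyran is impossible because ring B holds O=C9–C10=C5 s-trans, and a [2+2] adduct through C10 would be a donor–acceptor cyclobutane that re-opens to the six-membered product. The methyl on C5 points into the s-cis diene and would slow a synchronous thermal cycloaddition, but it is tolerated here because bond formation at C5 runs far ahead of closure at C2.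

**Step 6**
Reactants: 7 4β,5β-dimethyl-3α-(triethylsilyloxy)decal-1(10)-en-9-one
Product: 9 4β,5β-dimethyl-3α-(triethylsilyloxy)-trans-decalin-9-one, via lithium enolate 8 (not isolated)
Conditions: Li, NH3(l), THF, t-BuOH (1 equiv), −78 °C; then NH4Cl
Reagents that add atoms: none
Why: Dissolving-metal (Birch-type) conjugate reduction of the enone protonates C1 and leaves the C9–C10 enolate, which is protonated at C10 on the α face (axial, anti to the adjacent C5 methyl) to give the trans-fused decalone, expected also to be the more stable ring-fusion epimer.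

**Step 7**
Reactants: 9 4β,5β-dimethyl-3α-(triethylsilyloxy)-trans-decalin-9-one
Product: 12 4β,5β-dimethyl-3α-(triethylsilyloxy)-trans-decal-7-en-9-one, via lithium enolate 10 (not isolated), via silyl enol ether 11 (not isolated)
Conditions: LiN(iPr)2, Me3SiCl, THF, −78 °C; then Pd(OAc)2 (10 mol%), O2 (1 atm), DMSO, rt
Reagents that add atoms: none
Why: Kinetic deprotonation at the unhindered C8 methylene (the C10 methine next to the quaternary C5 is much slower) followed by Saegusa–Ito dehydrogenation of the silyl enol ether (palladium enolate, β-hydride elimination from C7) gives the C7=C8 enone without changing a stereocenter.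

**Step 8**
Reactants: 12 4β,5β-dimethyl-3α-(triethylsilyloxy)-trans-decal-7-en-9-one
Product: 14 7α-(1-ethoxyethenyl)-4β,5β-dimethyl-3α-(triethylsilyloxy)-trans-decal-8-en-9-yl trifluoromethanesulfonate, via lithium enolate 13 (not isolated)
Conditions: CH2=C(OEt)Li (from ethyl vinyl ether and t-BuLi), CuI (0.5 equiv per Li), THF, −78 to −40 °C; then PhNTf2, −78 °C to rt
Reagents that add atoms: ethyl vinyl ether, C=COCC; N-phenylbis(trifluoromethanesulfonimide), O=S(=O)(N(c1ccccc1)S(=O)(=O)C(F)(F)F)C(F)(F)F
Why: Conjugate addition of the 1-ethoxyvinyl cuprate (an acetyl anion equivalent) delivers C11 to C7 on the α face, away from the axial C5 methyl that is syn-axial to the β face of C7, and O-triflation of the regiodefined enolate fixes the C8=C9 double bond.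

**Step 9**
Reactants: 14 7α-(1-ethoxyethenyl)-4β,5β-dimethyl-3α-(triethylsilyloxy)-trans-decal-8-en-9-yl trifluoromethanesulfonate
Product: 16 7α-acetyl-4β,5β-dimethyl-trans-decal-8-en-3α-ol, via enol ether alkene 15 (not isolated)
Conditions: Pd(OAc)2 (5 mol%), PPh3, HCO2H, Bu3N, DMF, 60 °C; then AcOH/THF/H2O (3:1:1), rt
Reagents that add atoms: water, O
Why: Palladium-catalysed formate reduction of the enol triflate (oxidative addition, hydride transfer from formate, reductive elimination) gives the C8=C9 alkene, and mild aqueous acid then hydrolyses the enol ether to the methyl ketone and cleaves the triethylsilyl ether without disturbing C7.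

**Step 10**
Reactants: 16 7α-acetyl-4β,5β-dimethyl-trans-decal-8-en-3α-ol
Product: 17 7α-acetyl-4β,5β-dimethyl-trans-decalin-3α,8α,9α-triol
Conditions: OsO4 (2 mol%), NMO, acetone/H2O (5:1), 0 °C to rt
Reagents that add atoms: N-methylmorpholine N-oxide, C[N+]1([O-])CCOCC1; water, O
Why: Catalytic OsO4 cis-dihydroxylation ([3+2] osmate ester formation, hydrolysis) takes the α face of the C8=C9 alkene because the axial C5 methyl shields the β face at C9, as in 5α-Δ6 steroids, so the 8α (axial) and 9α (equatorial) hydroxyls are set together.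

**Step 11**
Reactants: 17 7α-acetyl-4β,5β-dimethyl-trans-decalin-3α,8α,9α-triol
Product: 18 7α-acetyl-8α,9α-(isopropylidenedioxy)-4β,5β-dimethyl-trans-decalin-3α-ol
Conditions: Me2C(OMe)2, PPTS (cat.), acetone, rt
Reagents that add atoms: 2,2-dimethoxypropane, COC(C)(C)OC
Why: Acid-catalysed transketalisation forms the five-membered isopropylidene ketal only on the cis-8,9-diol, the isolated C3 hydroxyl staying free after aqueous work-up.

**Step 12**
Reactants: 18 7α-acetyl-8α,9α-(isopropylidenedioxy)-4β,5β-dimethyl-trans-decalin-3α-ol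
Product: 19 8α,9α-(isopropylidenedioxy)-4β,5β-dimethyl-7α-(prop-1-en-2-yl)-trans-decalin-3α-ol
Conditions: Ph3PCH3Br, KOtBu (3.5 equiv each), THF, 0 °C to rt
Reagents that add atoms: methyltriphenylphosphonium bromide, C[P+](c1ccccc1)(c1ccccc1)c1ccccc1.[Br-]
Why: Wittig methylenation of the methyl ketone (excess ylide covers the free C3 hydroxyl) gives the isopropenyl group, and C7, epimerisable under these conditions, rests in its equatorial α configuration.

**Step 13**
Reactants: 20 (S)-pent-1-yn-3-ol
Product: 23 (S)-4-hydroxyhex-2-ynoic acid, via dilithio acetylide 21 (not isolated), via dilithium carboxylate 22 (not isolated)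
Conditions: n-BuLi (2.2 equiv), THF, −78 °C; CO2; then 1 M HCl
Reagents that add atoms: carbon dioxide, O=C=O
Why: C-carboxylation of the lithium acetylide of the O-lithiated propargylic alcohol with CO2 is a standard route to 4-hydroxyalk-2-ynoic acids and does not touch the stereocenter.

**Step 14**
Reactants: 23 (S)-4-hydroxyhex-2-ynoic acid
Product: 24 tert-butyl (S)-4-hydroxyhex-2-ynoate
Conditions: Cl3CC(=NH)OtBu (2 equiv), CH2Cl2/cyclohexane, rt
Reagents that add atoms: tert-butyl 2,2,2-trichloroacetimidate, CC(C)(C)OC(=N)C(Cl)(Cl)Cl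
Why: Uncatalysed O-tert-butylation by the trichloroacetimidate (protonation of the imidate by the acid, tert-butyl transfer) esterifies the acidic ynoic acid and leaves the secondary alcohol free.

**Step 15**
Reactants: 24 tert-butyl (S)-4-hydroxyhex-2-ynoate; 25 hex-2-ynoic acid
Product: 26 tert-butyl (S)-4-(hex-2-ynoyloxy)hex-2-ynoate
Conditions: DCC, DMAP (5 mol%), CH2Cl2, 0 °C
Reagents that add atoms: none
Why: Steglich esterification (O-acylisourea, acyl transfer by DMAP) acylates the propargylic hydroxyl with retention at the carbinol carbon.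

**Step 16**
Reactants: 26 tert-butyl (S)-4-(hex-2-ynoyloxy)hex-2-ynoate
Product: 27 (S)-4-(hex-2-ynoyloxy)hex-2-ynoic acid
Conditions: TFA, CH2Cl2, 0 °C
Reagents that add atoms: none
Why: Acidolysis of the tert-butyl ester (loss of the tert-butyl cation as isobutene) frees the carboxylic acid while the propargylic ester and both alkynes are stable to acid.

**Step 17**
Reactants: 19 8α,9α-(isopropylidenedioxy)-4β,5β-dimethyl-7α-(prop-1-en-2-yl)-trans-decalin-3α-ol; 27 (S)-4-(hex-2-ynoyloxy)hex-2-ynoic acid
Product: 28 8α,9α-(isopropylidenedioxy)-4β,5β-dimethyl-7α-(prop-1-en-2-yl)-trans-decalin-3α-yl (S)-4-(hex-2-ynoyloxy)hex-2-ynoate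
Conditions: DCC, DMAP (10 mol%), CH2Cl2, −10 °C to rt
Reagents that add atoms: none
Why: Steglich esterification of the equatorial C3 hydroxyl, the only free hydroxyl of 19, with an alkynoic acid that has no alkene geometry to lose, proceeds with retention at C3.

**Step 18**
Reactants: 28 8α,9α-(isopropylidenedioxy)-4β,5β-dimethyl-7α-(prop-1-en-2-yl)-trans-decalin-3α-yl (S)-4-(hex-2-ynoyloxy)hex-2-ynoate
Product: 29 8α,9α-dihydroxy-4β,5β-dimethyl-7α-(prop-1-en-2-yl)-trans-decalin-3α-yl (S)-4-(hex-2-ynoyloxy)hex-2-ynoate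
Conditions: AcOH/H2O (4:1), 40 °C
Reagents that add atoms: none
Why: Acid-catalysed hydrolysis of the isopropylidene ketal frees the 8,9-diol under conditions that leave the esters, the alkynes and the isopropenyl group intact.

**Step 19**
Reactants: 29 8α,9α-dihydroxy-4β,5β-dimethyl-7α-(prop-1-en-2-yl)-trans-decalin-3α-yl (S)-4-(hex-2-ynoyloxy)hex-2-ynoate
Product: 30 CNP0271544.1
Conditions: H2 (1 atm), Pd/CaCO3 poisoned with Pb(OAc)2, quinoline, EtOAc, rt, stopped after 2 equiv H2
Reagents that add atoms: none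
Why: Syn semi-hydrogenation of both conjugated alkynes on the lead-poisoned palladium surface gives the two (Z)-enoates in one step, the 1,1-disubstituted isopropenyl group being inert under quinoline-moderated conditions.

**Compound list**
1 | 3-methylcyclohex-2-en-1-one | CC1=CC(=O)CCC1 | starting material
2 | 2-iodo-3-methylcyclohex-2-en-1-one | CC1=C(I)C(=O)CCC1 | intermediate
3 | 2-ethenyl-3-methylcyclohex-2-en-1-one | CC1=C(C=C)C(=O)CCC1 | intermediate
4 | prop-2-en-1-ol | C=CCO | starting material
5 | triethyl(prop-2-en-1-yloxy)silane | C=CCO[Si](CC)(CC)CC | intermediate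
6 | triethyl[(E)-prop-1-en-1-yloxy]silane | C/C=C/O[Si](CC)(CC)CC | intermediate
7 | 4β,5β-dimethyl-3α-(triethylsilyloxy)decal-1(10)-en-9-one (3R,4R,5R) | C1C[C@]2(C)[C@@H](C)[C@H](O[Si](CC)(CC)CC)CC=C2C(=O)C1 | intermediate
8 | lithium C9–C10 enolate of 9 | C1C[C@]2(C)[C@@H](C)[C@H](O[Si](CC)(CC)CC)CCC2=C(O[Li])C1 | intermediate
9 | 4β,5β-dimethyl-3α-(triethylsilyloxy)-trans-decalin-9-one (10α-H; 3R,4R,5R,10R) | C1C[C@]2(C)[C@@H](C)[C@H](O[Si](CC)(CC)CC)CC[C@H]2C(=O)C1 | intermediate
10 | lithium C8–C9 enolate of 9 | C1C[C@]2(C)[C@@H](C)[C@H](O[Si](CC)(CC)CC)CC[C@H]2C(O[Li])=C1 | intermediate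
11 | C8–C9 trimethylsilyl enol ether of 9 | C1C[C@]2(C)[C@@H](C)[C@H](O[Si](CC)(CC)CC)CC[C@H]2C(O[Si](C)(C)C)=C1 | intermediate
12 | 4β,5β-dimethyl-3α-(triethylsilyloxy)-trans-decal-7-en-9-one (3R,4R,5R,10R) | C1[C@]2(C)[C@@H](C)[C@H](O[Si](CC)(CC)CC)CC[C@H]2C(=O)C=C1 | intermediate
13 | lithium C8–C9 enolate carrying 7α-(1-ethoxyethenyl) | C=C(OCC)[C@@H]1C[C@]2(C)[C@@H](C)[C@H](O[Si](CC)(CC)CC)CC[C@H]2C(O[Li])=C1 | intermediate
14 | 7α-(1-ethoxyethenyl)-4β,5β-dimethyl-3α-(triethylsilyloxy)-trans-decal-8-en-9-yl trifluoromethanesulfonate | C=C(OCC)[C@@H]1C[C@]2(C)[C@@H](C)[C@H](O[Si](CC)(CC)CC)CC[C@H]2C(OS(=O)(=O)C(F)(F)F)=C1 | intermediate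
15 | 7α-(1-ethoxyethenyl)-4β,5β-dimethyl-3α-(triethylsilyloxy)-trans-decal-8-ene | C=C(OCC)[C@@H]1C[C@]2(C)[C@@H](C)[C@H](O[Si](CC)(CC)CC)CC[C@H]2C=C1 | intermediate
16 | 7α-acetyl-4β,5β-dimethyl-trans-decal-8-en-3α-ol | CC(=O)[C@@H]1C[C@]2(C)[C@@H](C)[C@H](O)CC[C@H]2C=C1 | intermediate
17 | 7α-acetyl-4β,5β-dimethyl-trans-decalin-3α,8α,9α-triol | CC(=O)[C@@H]1C[C@]2(C)[C@@H](C)[C@H](O)CC[C@H]2[C@H](O)[C@@H]1O | intermediate
18 | 7α-acetyl-8α,9α-(isopropylidenedioxy)-4β,5β-dimethyl-trans-decalin-3α-ol | CC(=O)[C@@H]1C[C@]2(C)[C@@H](C)[C@H](O)CC[C@H]2[C@H](OC(C)(C)O3)[C@@H]13 | intermediate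
19 | 8α,9α-(isopropylidenedioxy)-4β,5β-dimethyl-7α-(prop-1-en-2-yl)-trans-decalin-3α-ol (3R,4R,5R,7S,8R,9S,10R) | C=C(C)[C@@H]1C[C@]2(C)[C@@H](C)[C@H](O)CC[C@H]2[C@H](OC(C)(C)O3)[C@@H]13 | intermediate
20 | (S)-pent-1-yn-3-ol | C#C[C@H](CC)O | starting material
21 | dilithio derivative of 20 (lithium alkoxide, lithium acetylide) | [Li]C#C[C@H](CC)O[Li] | intermediate
22 | dilithium salt of 23 | [Li]OC(=O)C#C[C@H](CC)O[Li] | intermediate
23 | (S)-4-hydroxyhex-2-ynoic acid | OC(=O)C#C[C@H](CC)O | intermediate
24 | tert-butyl (S)-4-hydroxyhex-2-ynoate | CC(C)(C)OC(=O)C#C[C@H](CC)O | intermediate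
25 | hex-2-ynoic acid | CCCC#CC(=O)O | starting material
26 | tert-butyl (S)-4-(hex-2-ynoyloxy)hex-2-ynoate | CC(C)(C)OC(=O)C#C[C@H](CC)OC(=O)C#CCCC | intermediate
27 | (S)-4-(hex-2-ynoyloxy)hex-2-ynoic acid | OC(=O)C#C[C@H](CC)OC(=O)C#CCCC | intermediate
28 | 8α,9α-(isopropylidenedioxy)-4β,5β-dimethyl-7α-(prop-1-en-2-yl)-trans-decalin-3α-yl (S)-4-(hex-2-ynoyloxy)hex-2-ynoate | C=C(C)[C@@H]1C[C@]2(C)[C@@H](C)[C@H](OC(=O)C#C[C@H](CC)OC(=O)C#CCCC)CC[C@H]2[C@H](OC(C)(C)O3)[C@@H]13 | intermediate
29 | 8α,9α-dihydroxy-4β,5β-dimethyl-7α-(prop-1-en-2-yl)-trans-decalin-3α-yl (S)-4-(hex-2-ynoyloxy)hex-2-ynoate | C=C(C)[C@@H]1C[C@]2(C)[C@@H](C)[C@H](OC(=O)C#C[C@H](CC)OC(=O)C#CCCC)CC[C@H]2[C@H](O)[C@@H]1O | intermediate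
30 | CNP0271544.1, (1R,2R,4aR,5S,6R,7S,8aR)-5,6-dihydroxy-1,8a-dimethyl-7-(prop-1-en-2-yl)decahydronaphthalen-2-yl (2Z,4S)-4-[(2Z)-hex-2-enoyloxy]hex-2-enoate | C=C(C)[C@@H]1C[C@]2(C)[C@@H](C)[C@H](OC(=O)/C=C\[C@H](CC)OC(=O)/C=C\CCC)CC[C@H]2[C@H](O)[C@@H]1O | target

**Step count and risks**
Total step count: 19. Longest linear sequence: 13 steps (1, 2, 5 to 12, 17 to 19) from 3-methylcyclohex-2-en-1-one.

Steps most likely to fail:

1. Step 5 (proposed new method). The catalyst may discriminate the diene faces poorly, 3 may oligomerise under the strong acid before cycloaddition, or a second enol silane may add to the product enone. The fallback uses known chemistry, sets out from 3 and returns at 9, and moves stereocontrol into the dienophile. (S)-1-(2,4,6-Triisopropylphenyl)ethanol is O-allylated under phase-transfer conditions (allyl bromide, 50% NaOH, Bu4NHSO4) to the allyl ether F1 and isomerised with [Ir(cod)(PMePh2)2]PF6/H2 to the (E)-prop-1-enyl ether F2. An EtAlCl2-promoted inverse-demand Diels–Alder reaction of 3 with F2 (CH2Cl2, −78 °C), in which the aryl group shields one face of the enol ether, should give the auxiliary-bearing enone F3; the antipodal alcohol is taken if the (S)-auxiliary exposes the wrong face. Li/NH3 then reduces the enone and cleaves the benzylic C–O bond in the same flask, through the dilithium enolate alkoxide F4, to the hydroxy ketone F5, and Et3SiCl/imidazole returns the route to 9.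

2. Step 8. Transfer of the oxygenated vinyl group to the hindered enone may be sluggish, and the enolate may be protonated before O-triflation. The fallback sets out from 12 and returns at 16. Lithium divinylcuprate adds to C7 to give the lithium enolate F6, which is triflated with PhNTf2 to the 7α-vinyl enol triflate F7. Pd(OAc)2/PPh3/HCO2H/Bu3N reduces it to the 7α-vinyl alkene F8. Tsuji–Wacker oxidation (PdCl2, CuCl, O2, DMF/H2O) of the monosubstituted vinyl group, which reacts much faster than the cis-disubstituted ring alkene, gives the methyl ketone silyl ether F9, and AcOH/THF/H2O removes the silyl group to reach 16.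

3. Step 19. The conjugated (Z)-enoates may be over-reduced, the isopropenyl group partly reduced, or Z to E isomerisation may occur on the catalyst. The fallback sets out from 26 (with 19) and returns at 30, and sets the alkene geometry before the coupling. Ester 26 is semi-hydrogenated on the fragment (H2, Pd/CaCO3 poisoned with Pb(OAc)2, quinoline), where no other alkene is present, to the (Z,Z)-tert-butyl ester F10, and TFA gives the (Z,Z)-acid F11. 1-Chloro-N,N,2-trimethylprop-1-en-1-amine converts it under neutral conditions into the acid chloride F12, which acylates 19 (2,6-lutidine, CH2Cl2, −20 °C) without nucleophilic catalysis to give the target acetonide F13. AcOH/H2O (4:1) then gives 30.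

**Further compounds**
F1 | step 5 | (S)-allyl 1-(2,4,6-triisopropylphenyl)ethyl ether | C[C@H](OCC=C)c1c(C(C)C)cc(C(C)C)cc1C(C)C
F2 | step 5 | (S)-(E)-prop-1-enyl 1-(2,4,6-triisopropylphenyl)ethyl ether | C[C@H](O/C=C/C)c1c(C(C)C)cc(C(C)C)cc1C(C)C
F3 | step 5 | 4β,5β-dimethyl-3α-[(S)-1-(2,4,6-triisopropylphenyl)ethoxy]decal-1(10)-en-9-one | C1C[C@]2(C)[C@@H](C)[C@H](O[C@@H](C)c3c(C(C)C)cc(C(C)C)cc3C(C)C)CC=C2C(=O)C1
F4 | step 5 | dilithium C9–C10 enolate 3α-alkoxide | C1C[C@]2(C)[C@@H](C)[C@H](O[Li])CCC2=C(O[Li])C1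
F5 | step 5 | 3α-hydroxy-4β,5β-dimethyl-trans-decalin-9-one | C1C[C@]2(C)[C@@H](C)[C@H](O)CC[C@H]2C(=O)C1
F6 | step 8 | lithium C8–C9 enolate carrying 7α-ethenyl | C=C[C@@H]1C[C@]2(C)[C@@H](C)[C@H](O[Si](CC)(CC)CC)CC[C@H]2C(O[Li])=C1
F7 | step 8 | 7α-ethenyl-4β,5β-dimethyl-3α-(triethylsilyloxy)-trans-decal-8-en-9-yl trifluoromethanesulfonate | C=C[C@@H]1C[C@]2(C)[C@@H](C)[C@H](O[Si](CC)(CC)CC)CC[C@H]2C(OS(=O)(=O)C(F)(F)F)=C1
F8 | step 8 | 7α-ethenyl-4β,5β-dimethyl-3α-(triethylsilyloxy)-trans-decal-8-ene | C=C[C@@H]1C[C@]2(C)[C@@H](C)[C@H](O[Si](CC)(CC)CC)CC[C@H]2C=C1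
F9 | step 8 | 7α-acetyl-4β,5β-dimethyl-3α-(triethylsilyloxy)-trans-decal-8-ene | CC(=O)[C@@H]1C[C@]2(C)[C@@H](C)[C@H](O[Si](CC)(CC)CC)CC[C@H]2C=C1
F10 | step 19 | tert-butyl (2Z,4S)-4-[(2Z)-hex-2-enoyloxy]hex-2-enoate | CC(C)(C)OC(=O)/C=C\[C@H](CC)OC(=O)/C=C\CCC
F11 | step 19 | (2Z,4S)-4-[(2Z)-hex-2-enoyloxy]hex-2-enoic acid | OC(=O)/C=C\[C@H](CC)OC(=O)/C=C\CCC
F12 | step 19 | (2Z,4S)-4-[(2Z)-hex-2-enoyloxy]hex-2-enoyl chloride | ClC(=O)/C=C\[C@H](CC)OC(=O)/C=C\CCC
F13 | step 19 | 8,9-O-isopropylidene derivative of 30 | C=C(C)[C@@H]1C[C@]2(C)[C@@H](C)[C@H](OC(=O)/C=C\[C@H](CC)OC(=O)/C=C\CCC)CC[C@H]2[C@H](OC(C)(C)O3)[C@@H]13
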